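**Plan**

- Retrosynthesis: the isobutyryl ketone and its α-centre are cut first (aldol, oxidation, kinetic protonation), then the O–CH bond of ring A (δ-lactone) by oxygen insertion into a cyclopentanone. Ring C (γ-lactone) is cut by tethered C-acylation, methylation and radical hydroxyalkylation, ring B (cyclopentanone) at an aldol C=C. Last, the bond from the spiro carbon to the ring A carbonyl carbon is cut by reversing a 1,2-acyl shift, which unfolds the spiro centre to the 2,3-epoxide of a transposed (S)-carvone.
- Enabling feature: the spiro carbon carries two acyl carbons (the ring A C=O and the ring B C=O), and ring A holds the isopropenyl CH two atoms away. This is the retron of an epoxy-ketone ring contraction on the carvone skeleton: carvone C-1 becomes the spiro carbon, C-2 the ring B ketone, C-3 the ring A carbonyl, and the carvone methyl the quaternary carbon at the ring B/C fusion.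
- Forward order: carvone six-ring → transposed 3-alkyl enone → trans epoxide → ring contraction (ring A as a cyclopentanone bearing acetyl) → ring B → ring C → oxygen insertion to the δ-lactone → side-chain ketone.
- Stereochemistry: the isopropenyl centre comes from (S)-carvone; the spiro centre from trans epoxidation followed by an invertive acyl shift; the ring B/C CH from a face-selective radical addition; the methyl-bearing quaternary centre from the enforced cis ring fusion; the O–CH centre of ring A from a final kinetic protonation.

Key step: step 4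

Remark: the Grignard reagent of step 1 is taken as its commercial THF solution. The carbinol centre made in step 9 is carried as a mixture and the adjacent α-centre is drawn as the expected trans epimer, since the first is erased in step 11 and the second is reset in step 12.

**Route**

Step 1
Reactants: 1 (S)-carvone; 2 (1,3-dioxolan-2-ylmethyl)magnesium bromide
Product: 3 (5S)-1-(1,3-dioxolan-2-ylmethyl)-2-methyl-5-(prop-1-en-2-yl)cyclohex-2-en-1-ol (both C-1 epimers)
Conditions: THF, −78 → 0 °C; then H2O
Reagents that add atoms: none
Why: Grignard reagents add in 1,2-fashion to the carvone carbonyl, giving the tertiary allylic alcohol needed for transposition; the new carbinol centre is lost in step 2 and the isopropenyl-bearing centre of the chiral pool terpene is untouched.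

Step 2
Reactants: 3 tertiary allylic alcohol
Product: 4 (5R)-3-(1,3-dioxolan-2-ylmethyl)-2-methyl-5-(prop-1-en-2-yl)cyclohex-2-en-1-one
Conditions: pyridinium chlorochromate [C5H5NH][CrO3Cl], 4 Å molecular sieves, CH2Cl2, rt
Reagents that add atoms: pyridinium chlorochromate, [O-][Cr](=O)(=O)Cl.c1cc[nH+]cc1
Why: Babler–Dauben oxidative transposition, in which the chromate ester of the tertiary allylic alcohol undergoes a [3,3]-shift and the secondary chromate is oxidised, should give the enone with the former carvone methyl on the α-carbon and the new side chain on the β-carbon.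

Step 3
Reactants: 4 transposed enone
Product: 5 (1R,4R,6S)-6-(1,3-dioxolan-2-ylmethyl)-1-methyl-4-(prop-1-en-2-yl)-7-oxabicyclo[4.1.0]heptan-2-one (epoxide oxygen trans to isopropenyl)
Conditions: 30% H2O2, NaOH (0.3 equiv), MeOH, 0 °C → rt
Reagents that add atoms: hydrogen peroxide, OO
Why: Weitz–Scheffer epoxidation, in which hydroperoxide adds axially to the β-carbon anti to the isopropenyl group as with carvone itself and the enolate closes the oxirane on the same face, should place the epoxide oxygen trans to isopropenyl while the isolated alkene and the acetal stay inert to the nucleophilic oxidant.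

Step 4
Reactants: 5 epoxy ketone
Product: 6 (2R,4R)-2-acetyl-2-(1,3-dioxolan-2-ylmethyl)-4-(prop-1-en-2-yl)cyclopentan-1-one (side chain cis, acetyl trans to isopropenyl)
Conditions: BF3·OEt2 (0.5 equiv), CH2Cl2, −40 → 0 °C
Reagents that add atoms: none
Why: BF3 coordination to the epoxide oxygen ionises the C–O bond at the fully alkylated β-carbon (the future spiro carbon) while the ring carbonyl carbon migrates from the α-carbon to this centre in a concerted 1,2-acyl shift, the α-carbon collapsing to the acetyl C=O. The closest known reaction type is the Lewis-acid rearrangement of 2,3-epoxycyclohexanones to 2-acylcyclopentanones. The cyclopentanone (ring A before oxygen insertion) is closed by ring contraction, the new bond forming through a three-centre 1,2-shift inside the six-membered ring and not by an end-to-end cyclisation. The new quaternary stereocentre forms with inversion at the migration terminus, so its configuration is dictated by the epoxide face that step 3 placed trans to isopropenyl, which leaves the side chain cis and the acetyl group trans to isopropenyl. The step needs opening at the β- and not the α-carbon and acyl instead of methyl migration; the first is secured by the tertiary alkyl character of the β-carbon against the α-keto position, the second by the much higher migratory aptitude of acyl groups in this manifold. Substoichiometric Lewis acid at low temperature is chosen so that the dioxolane and the isopropenyl group should survive.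

Step 5
Reactants: 6 acetyl cyclopentanone acetal
Product: 8 (5R,8R)-8-(prop-1-en-2-yl)spiro[4.4]non-2-ene-1,6-dione, via keto aldehyde 7 (not isolated)
Conditions: 1 M HCl, THF, rt; then piperidine, AcOH (cat.), PhMe, 80 °C
Reagents that add atoms: none
Why: aqueous acid unmasks the aldehyde and amine–acid catalysis effects the intramolecular aldol condensation of the acetyl methyl group onto it, closing ring B as a cyclopentenone without the hydroxide or alkoxide that would cleave the non-enolisable 1,3-diketone by retro-Claisen reaction.

Step 6
Reactants: 8 spiro enone; 9 propan-2-ol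
Product: 10 (3S,5S,8R)-3-(2-hydroxypropan-2-yl)-8-(prop-1-en-2-yl)spiro[4.4]nonane-1,6-dione
Conditions: (n-Bu4N)4[W10O32] (2 mol %), MeCN with excess propan-2-ol as co-solvent, 390 nm LEDs, rt
Reagents that add atoms: none
Why: in this Giese addition, decatungstate hydrogen-atom abstraction from the carbinol C–H of 9 gives the nucleophilic 2-hydroxyprop-2-yl radical, which should add to the β-carbon of the ring B enone from the face flanked by the ring A carbonyl and not by the ring A methylene (smaller flanking group, O–H···O=C contact), setting the ring B/C CH centre and leaving the electron-rich isopropenyl group alone; the reduced catalyst returns the hydrogen atom to the α-carbon, so both reactants end up entirely in the product.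

Step 7
Reactants: 10 hydroxy diketone
Product: 11 phenyl 2-[(3S,5S,8R)-1,6-dioxo-8-(prop-1-en-2-yl)spiro[4.4]nonan-3-yl]propan-2-yl carbonate
Conditions: PhOC(O)Cl, pyridine, DMAP (cat.), CH2Cl2, 0 °C → rt
Reagents that add atoms: phenyl chloroformate, O=C(Cl)Oc1ccccc1
Why: amine-catalysed acylation of the tertiary alcohol installs an aryl carbonate as a one-carbon tether that becomes the ring C carbonyl carbon, and it avoids generating an alkoxide next to the 1,3-diketone.

Step 8
Reactants: 11 phenyl carbonate
Product: 13 spiro tricyclic diketo lactone (rings B and C of the target, cis-fused, angular methyl in place, spiro-joined to a 4-isopropenylcyclopentan-1-one), via β-keto lactone 12 (not isolated)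
Conditions: LiN(SiMe3)2 (2.1 equiv), THF, −78 → 0 °C; then MeI, 0 °C → rt; H2O work-up
Reagents that add atoms: iodomethane, CI
Why: in this intramolecular Claisen-type C-acylation the ring B ketone enolate attacks the tethered carbonate in a 5-(enolexo)-exo-trig closure with loss of phenoxide (the ring A enolate has no electrophile in reach and is returned by proton transfer), the doubly stabilised enolate is then C-methylated, and because the five–five fusion can only be cis the new quaternary centre follows from the neighbouring CH centre.

Step 9
Reactants: 13 spiro tricyclic diketo lactone; 14 2-methylpropanal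
Product: 15 aldol adduct of 13 carrying a 1-hydroxy-2-methylpropyl group on the ring A α-carbon (trans to isopropenyl expected; carbinol epimers)
Conditions: n-Bu2BOTf, i-Pr2NEt, CH2Cl2, −78 → 0 °C; 14, −78 °C; then pH 7 buffer, MeOH, 30% H2O2, 0 °C
Reagents that add atoms: none
Why: boron-mediated aldol addition at the only enolisable position left (the ring A α-CH2) attaches the carbinol that becomes the isobutyryl group, the covalent boron aldolate avoids a free alkoxide, and the configurations of the two new centres do not matter because they are erased in step 11 and reset in step 12.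

Step 10
Reactants: 15 aldol adduct
Product: 16 hydroxy δ-lactone (ring A closed; O–CH centre epimeric to the target, carbinol epimers)
Conditions: Me3SiOOSiMe3, Me3SiOTf (0.2 equiv), CH2Cl2, −40 → 0 °C; then 1 M HCl
Reagents that add atoms: bis(trimethylsilyl) peroxide, C[Si](C)(C)OO[Si](C)(C)C
Why: in this Baeyer–Villiger oxidation the silyl peroxide adds to the ring A ketone and the secondary α-carbon should migrate with retention in preference to the spiro carbon, whose migratory aptitude is lowered by its second acyl substituent; the silyl peroxide system does not epoxidise the isopropenyl group, and the ring B ketone, flanked by two quaternary acyl-bearing carbons, should not react.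

Step 11
Reactants: 16 hydroxy δ-lactone
Product: 17 epimer of the target at the O–CH carbon of ring A
Conditions: Dess–Martin periodinane, CH2Cl2, 0 °C → rt
Reagents that add atoms: none
Why: Dess–Martin oxidation converts the secondary carbinol into the isobutyryl ketone under neutral conditions that leave the alkene and both lactones untouched.

Step 12
Reactants: 17 epimeric keto lactone
Product: 19 target CNP0216954.1, via silyl enol ether 18 (not isolated)
Conditions: Me3SiOTf, Et3N, CH2Cl2, −78 → 0 °C; then n-Bu4NF, AcOH, THF, −78 °C
Reagents that add atoms: none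
Why: soft enolisation gives the silyl enol ether exocyclic to ring A, in which allylic 1,3-strain forces the neighbouring isopropenyl group pseudoaxial, and low-temperature protodesilylation should then deliver the proton to the opposite face, placing the isobutyryl group cis to isopropenyl as in the target (convergent for either epimer; enolisation toward the isopropyl side is unproductive but harmless).

**Compound list**

1 | (S)-carvone, (5S)-2-methyl-5-(prop-1-en-2-yl)cyclohex-2-en-1-one | CC1=CC[C@@H](CC1=O)C(C)=C | starting material
2 | (1,3-dioxolan-2-ylmethyl)magnesium bromide, BrMgCH2CH(OCH2CH2O) | Br[Mg]CC1OCCO1 | starting material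
3 | (5S)-1-(1,3-dioxolan-2-ylmethyl)-2-methyl-5-(prop-1-en-2-yl)cyclohex-2-en-1-ol, C-1 epimers | CC1=CC[C@@H](CC1(O)CC2OCCO2)C(C)=C | intermediate
4 | (5R)-3-(1,3-dioxolan-2-ylmethyl)-2-methyl-5-(prop-1-en-2-yl)cyclohex-2-en-1-one | CC1=C(CC2OCCO2)C[C@@H](C(C)=C)CC1=O | intermediate
5 | (1R,4R,6S)-6-(1,3-dioxolan-2-ylmethyl)-1-methyl-4-(prop-1-en-2-yl)-7-oxabicyclo[4.1.0]heptan-2-one | C[C@@]12O[C@]1(CC3OCCO3)C[C@@H](C(C)=C)CC2=O | intermediate
6 | (2R,4R)-2-acetyl-2-(1,3-dioxolan-2-ylmethyl)-4-(prop-1-en-2-yl)cyclopentan-1-one | CC(=O)[C@]1(CC2OCCO2)C[C@@H](C(C)=C)CC1=O | intermediate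
7 | 2-[(1R,4R)-1-acetyl-2-oxo-4-(prop-1-en-2-yl)cyclopentyl]acetaldehyde | CC(=O)[C@]1(CC=O)C[C@@H](C(C)=C)CC1=O | intermediate
8 | (5R,8R)-8-(prop-1-en-2-yl)spiro[4.4]non-2-ene-1,6-dione | O=C1C=CC[C@]12C[C@@H](C(C)=C)CC2=O | intermediate
9 | propan-2-ol | CC(C)O | starting material
10 | (3S,5S,8R)-3-(2-hydroxypropan-2-yl)-8-(prop-1-en-2-yl)spiro[4.4]nonane-1,6-dione | O=C1C[C@@H](C(C)(C)O)C[C@]12C[C@@H](C(C)=C)CC2=O | intermediate
11 | phenyl 2-[(3S,5S,8R)-1,6-dioxo-8-(prop-1-en-2-yl)spiro[4.4]nonan-3-yl]propan-2-yl carbonate | O=C1C[C@@H](C(C)(C)OC(=O)Oc3ccccc3)C[C@]12C[C@@H](C(C)=C)CC2=O | intermediate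
12 | β-keto lactone: as 13 with H in place of the angular methyl, cis ring fusion, present as its lithium enolate | C=C(C)[C@@H]1C[C@]2(C[C@@H]3C(C)(C)OC(=O)[C@@H]3C2=O)C(=O)C1 | intermediate
13 | spiro tricyclic diketo lactone: cis-fused gem-dimethyl γ-lactone/cyclopentanone with angular methyl (rings C and B of the target), spiro-joined at the ketone α-carbon to 4-isopropenylcyclopentan-1-one; four stereocentres as in the target | C=C(C)[C@@H]1C[C@]2(C[C@@H]3C(C)(C)OC(=O)[C@]3(C)C2=O)C(=O)C1 | intermediate
14 | 2-methylpropanal | CC(C)C=O | starting material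
15 | aldol adduct: 13 with a 1-hydroxy-2-methylpropyl group on the ring A α-carbon, trans to isopropenyl, carbinol epimers | C=C(C)[C@@H]1C[C@]2(C[C@@H]3C(C)(C)OC(=O)[C@]3(C)C2=O)C(=O)[C@H]1C(O)C(C)C | intermediate
16 | hydroxy δ-lactone: target skeleton with CH(OH)CH(CH3)2 in place of the isobutyryl group, O–CH centre epimeric to the target | C=C(C)[C@@H]1C[C@]2(C[C@@H]3C(C)(C)OC(=O)[C@]3(C)C2=O)C(=O)O[C@H]1C(O)C(C)C | intermediate
17 | epimer of the target at the O–CH carbon of ring A (isobutyryl trans to isopropenyl) | C=C(C)[C@@H]1C[C@]2(C[C@@H]3C(C)(C)OC(=O)[C@]3(C)C2=O)C(=O)O[C@H]1C(=O)C(C)C | intermediate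
18 | trimethylsilyl enol ether of 17, double bond exocyclic to ring A | C=C(C)[C@@H]1C[C@]2(C[C@@H]3C(C)(C)OC(=O)[C@]3(C)C2=O)C(=O)OC1=C(O[Si](C)(C)C)C(C)C | intermediate
19 | CNP0216954.1 | C=C(C)[C@@H]1C[C@]2(C[C@@H]3C(C)(C)OC(=O)[C@]3(C)C2=O)C(=O)O[C@@H]1C(=O)C(C)C | target

**Step count and risks**

Total step count: 12. Longest linear sequence: 12 steps (from 1).

Steps most likely to fail:

Step 6 – the radical addition may show too little facial selectivity, because the spiro centre distinguishes the two faces of ring B only through a CH2 against a C=O group. The fallback uses reagent control; it sets out from 1 and returns at 10. 2-Methylbut-3-yn-2-ol is silylated (t-BuMe2SiOTf, 2,6-lutidine) to tert-butyldimethyl[(2-methylbut-3-yn-2-yl)oxy]silane F1. Its lithium acetylide (n-BuLi, THF, −78 °C) adds to 1 to give the alkynyl carbinol F2. Oxidative transposition as in step 2 gives the enynone F3, epoxidation as in step 3 the epoxy ketone F4, and the ring contraction of step 4 the alkynyl diketone F5. Ph3PAuNTf2 in wet dioxane should hydrate the alkyne at the carbon remote from the spiro centre (carbonyl-assisted) to the triketone F6. KOt-Bu in t-BuOH closes ring B to the enone F7, whose β-carbon already carries the silyloxy-isopropyl group. Conjugate reduction with a chiral copper hydride (Cu(OAc)2, DTBM-SEGPHOS, polymethylhydrosiloxane; the ligand antipode is the one that delivers hydride to the ring B face syn to the ring A methylene) gives the silyl ether F8 under catalyst control. HF·pyridine then gives 10.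

Step 10 – the spiro carbon may migrate instead of the secondary carbon, or the β-hydroxy ketone may be lost by elimination under the Lewis acid. The fallback replaces the oxygen insertion by cleavage and re-closure; it sets out from 13 and returns at 17. The enolate of 13 (LiN(SiMe3)2, −78 °C) is hydroxylated with 2-(phenylsulfonyl)-3-phenyloxaziridine to the α-hydroxy ketone F9. Pb(OAc)4 in MeOH–PhH cleaves it to the aldehyde methyl ester F10. 2-(Propan-2-yl)-1,3-dithiane F11 (from 14 and propane-1,3-dithiol, BF3·OEt2) is lithiated (n-BuLi) and added to the aldehyde at −78 °C, and the resulting alkoxide closes ring A on the methyl ester to give the dithianyl lactone F12. MeI, CaCO3 in aqueous MeCN unmasks the ketone to give 17 as either epimer, which enters step 12.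

Step 12 – enolisation may go toward the isopropyl side, or the facial bias in the protonation may be too weak, leaving the isobutyryl group trans. The fallback sets the centre before oxygen insertion; it sets out from 15 and returns at 19. 15 is dehydrated (MsCl, Et3N; then DBU) to the (E)-alkylidene ketone F13. t-BuOOH and DBU give the spiro-epoxy ketone F14. SmI2 in THF–MeOH at −90 °C cleaves the α-C–O bond, and the samarium enolate should be protonated in situ from the face away from isopropenyl to give the cis β-hydroxy ketone F15. Oxygen insertion as in step 10 (retention) gives the cis hydroxy lactone F16, and Dess–Martin oxidation then gives 19 directly.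

Further compounds
F1 | step 6 | tert-butyldimethyl[(2-methylbut-3-yn-2-yl)oxy]silane | C#CC(C)(C)O[Si](C)(C)C(C)(C)C
F2 | step 6 | (5S)-1-[3-(tert-butyldimethylsilyloxy)-3-methylbut-1-yn-1-yl]-2-methyl-5-(prop-1-en-2-yl)cyclohex-2-en-1-ol, C-1 epimers | CC1=CC[C@@H](CC1(O)C#CC(C)(C)O[Si](C)(C)C(C)(C)C)C(C)=C
F3 | step 6 | (5R)-3-[3-(tert-butyldimethylsilyloxy)-3-methylbut-1-yn-1-yl]-2-methyl-5-(prop-1-en-2-yl)cyclohex-2-en-1-one | CC1=C(C#CC(C)(C)O[Si](C)(C)C(C)(C)C)C[C@@H](C(C)=C)CC1=O
F4 | step 6 | 2,3-epoxide of F3, oxygen trans to isopropenyl | C[C@@]12O[C@]1(C#CC(C)(C)O[Si](C)(C)C(C)(C)C)C[C@@H](C(C)=C)CC2=O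
F5 | step 6 | 2-acetyl-2-[3-(tert-butyldimethylsilyloxy)-3-methylbut-1-yn-1-yl]-4-(prop-1-en-2-yl)cyclopentan-1-one, alkynyl cis to isopropenyl | CC(=O)[C@]1(C#CC(C)(C)O[Si](C)(C)C(C)(C)C)C[C@@H](C(C)=C)CC1=O
F6 | step 6 | 2-acetyl-2-[3-(tert-butyldimethylsilyloxy)-3-methyl-2-oxobutyl]-4-(prop-1-en-2-yl)cyclopentan-1-one | CC(=O)[C@]1(CC(=O)C(C)(C)O[Si](C)(C)C(C)(C)C)C[C@@H](C(C)=C)CC1=O
F7 | step 6 | 3-[2-(tert-butyldimethylsilyloxy)propan-2-yl]-8-(prop-1-en-2-yl)spiro[4.4]non-2-ene-1,6-dione | O=C1C=C(C(C)(C)O[Si](C)(C)C(C)(C)C)C[C@]12C[C@@H](C(C)=C)CC2=O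
F8 | step 6 | tert-butyldimethylsilyl ether of 10 | O=C1C[C@@H](C(C)(C)O[Si](C)(C)C(C)(C)C)C[C@]12C[C@@H](C(C)=C)CC2=O
F9 | step 10 | α-hydroxy ketone: 13 with OH on the ring A α-carbon, trans to isopropenyl | C=C(C)[C@@H]1C[C@]2(C[C@@H]3C(C)(C)OC(=O)[C@]3(C)C2=O)C(=O)[C@H]1O
F10 | step 10 | seco aldehyde methyl ester: ring A opened, CO2CH3 on the spiro carbon, CHO on the isopropenyl-bearing carbon | C=C(C)[C@@H](C=O)C[C@@]1(C(=O)OC)C[C@@H]2C(C)(C)OC(=O)[C@]2(C)C1=O
F11 | step 10 | 2-(propan-2-yl)-1,3-dithiane | CC(C)C1SCCCS1
F12 | step 10 | dithianyl δ-lactone: 17 with the ketone masked as its 1,3-dithiane, O–CH epimers | C=C(C)[C@@H]1C[C@]2(C[C@@H]3C(C)(C)OC(=O)[C@]3(C)C2=O)C(=O)OC1C4(C(C)C)SCCCS4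
F13 | step 12 | (E)-2-methylpropylidene ketone from 15 | C=C(C)[C@@H]1C[C@]2(C[C@@H]3C(C)(C)OC(=O)[C@]3(C)C2=O)C(=O)/C1=C/C(C)C
F14 | step 12 | spiro-epoxy ketone from F13 | C=C(C)[C@@H]1C[C@]2(C[C@@H]3C(C)(C)OC(=O)[C@]3(C)C2=O)C(=O)C14OC4C(C)C
F15 | step 12 | cis β-hydroxy ketone: epimer of 15 at the ring A α-carbon | C=C(C)[C@@H]1C[C@]2(C[C@@H]3C(C)(C)OC(=O)[C@]3(C)C2=O)C(=O)[C@@H]1C(O)C(C)C
F16 | step 12 | cis hydroxy δ-lactone: epimer of 16 at the O–CH carbon | C=C(C)[C@@H]1C[C@]2(C[C@@H]3C(C)(C)OC(=O)[C@]3(C)C2=O)C(=O)O[C@@H]1C(O)C(C)C
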